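A small charge of electrophile, dripped in over 2.0 h, meets nucleophile at 3.00 times its amount, and each molecule faces one fork: wait in solution or become target.

| setting | gamma | zeta | flask |
|---|---|---|---|
| electrophile | 0.021 M (fed, over 2.0 h) | 0.033 M (fed, over 2.0 h) | 0.015 M (fed, over 2.0 h) |
| nucleophile | 0.045 M | 0.045 M | 0.0450 M |
| free base | 0.045 M | 0.045 M | 0.0450 M |
| remark | run made earlier | run made earlier |  |
| time |  |  | 2.0 h |

| run | time / min | target / % | electrophile / % |
|---|---|---|---|
| gamma | 15.0 | 6 | 7 |
| gamma | 30.0 | 8 | 14 |
| gamma | 50.0 | 18 | 20 |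
| gamma | 60.0 | 26 | 22 |
| gamma | 80.0 | 37 | 29 |
| gamma | 90.0 | 41 | 32 |
| gamma | 120 | 63 | 38 |
| zeta | 10.0 | 0 | 9 |
| zeta | 15.0 | 3 | 9 |
| zeta | 20.0 | 7 | 12 |
| zeta | 30.0 | 9 | 18 |
| zeta | 50.0 | 22 | 20 |
| zeta | 80.0 | 38 | 30 |
| zeta | 120 | 53 | 42 |

(standard deviation of a reading: 2 percentage points)

- percentages count the whole charge, also what has not yet gone in

1. amount of target in the flask at 2.0 h, in percent of the electrophile charged
2. amount of electrophile in the flask at 2.0 h, in percent of the electrophile charged

At the end of dosing, target plus electrophile reads 101 % in gamma and 95.0 % in zeta, so the reckoning here treats these two as the whole charge. Give a waiting molecule a pseudo-first-order rate k̄B̄, where B̄ is the mean of the nucleophile charged and the nucleophile left, counting one nucleophile per target. A molecule fed a time s before the end survives with chance e^(−k̄B̄s). Averaged over a steady dose, the electrophile left is S = (1 − e^(−x))/x, with x = k̄B̄ times the dosing time.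

One iteration of x = (1 − e^(−1/S))/S turns gamma's 38 % into 2.44 and zeta's 42 % into 2.16. With B̄ of 0.0384 M and 0.0363 M, the runs read 31.8 M⁻¹ h⁻¹ and 29.8 M⁻¹ h⁻¹. Their mean, 30.8 M⁻¹ h⁻¹, is k̄, the apparent rate constant: the chance per unit time and per unit of mean nucleophile that a waiting electrophile molecule becomes target.

For this flask, taking gamma's target share, B̄ is 0.0403 M and x is 2.48, so this reckoning gives 36.9 % electrophile and 63.1 % target.

The forecast, holding that “the rate follows what has been consumed”, gives target 64 % (59 % to 69 %) and electrophile 35 % (31 % to 39 %). Its electrophile lies 1.9 percentage points below this reckoning, which still falls inside its range.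

The flask holds 63.5 % target and 36.5 % electrophile, both inside the forecast's ranges. Its nucleophile stands at 45.8 % of charge, lower than the 78.8 % that one nucleophile per target leaves, so B̄ is a bookkeeping value and k̄ is apparent. Reckoned again with the flask's own target, k̄ returns 37.0 % electrophile.

    acid set free + free base ⇌ salt of the base, settled at all times (K = 35000 M⁻¹)
    nucleophile + acid set free ⇌ protonated nucleophile, settled at all times (K = 18000 M⁻¹)
    electrophile + nucleophile → acid set free + target (k = 49.0 M⁻¹ h⁻¹)
    crystals ⇌ acid set free, rate k4*(cs4 - [acid set free]) while solid is left; crystals form when [acid set free] > cs4 (solubility = 7.80 mM, k = 58.0 h⁻¹)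
    2 nucleophile → self-condensation product (k = 3.00 M⁻¹ h⁻¹)

For a neighbouring flask, charged with 0.026 M of electrophile, k̄ and gamma's target share give x = 2.27 and 39.5 % electrophile. That flask holds 41.2 % electrophile and 58.8 % target.

The earlier runs and the new flask stem from a simulated flask for an exercise.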